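# Synthesis plan for CNP0216929.1 (compound 29)

Locants used throughout: ring A is C1 (ketone), C2, C3, C4, C9, C10; ring B is C4–C9; ring C is C11–C15, with C11 bonded to C2, C12 the gem-dimethyl carbon and C13 the bromomethine.

## The problem

Compound 29 is a C20 bromoditerpenoid with a trans-fused bicyclic core. Ring A is a cyclohexenone and ring B a cyclohexane, sharing C4–C9, and the enone α-carbon C2 carries a 3-bromo-1,2,2-trimethylcyclopentyl ring C through a quaternary-to-sp2 bond (C11–C2). The six stereocentres fall into two sets that cannot relay to each other: C4, C5, C8 and C9 are contiguous on ring B, while C11 and C13 lie on ring C beyond the planar C2. Their mutual configuration must therefore come from joining two separately controlled pieces. Within ring B the quaternary C9 is the anchor: its axial methyl group can direct oxygenation at C4, methyl addition at C5 and the conformation in which C8 is substituted, but nothing can correct C9 later. Four centres are fully substituted (C4, C5, C9, C11), and both bromines sit on secondary carbons next to a quaternary one (C8 beside C9, C13 beside C12), the worst case for substitution and one prone to Wagner–Meerwein shifts. The tertiary allylic C4 carbinol (γ to the enone, part of a vicinal di-tertiary diol) and the C8 bromide (γ to the C1 carbonyl) will not tolerate hot base or ionising acid, so the diol must come last and the bromides must enter by clean SN2. The enabling feature is that C8–C9–C4 can be read as the C=O/α/β array of a 2-methylcyclohex-2-enone in ring B, with C5 carried as a ketal. The two bonds that attach ring A (C3–C4 and C10–C9) are trans, which is the result of adding a nucleophile at the β-carbon and then an electrophile at the α-carbon.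

## Retrosynthesis

**C5–CH3 and C4–O.** Cutting the C5–methyl bond of 29 gives α-hydroxy ketone 28, and cutting the C4–O bond gives ene-dione 26. Compared with making the diol from a C4=C5 olefin, this order uses the C5 carbonyl twice: it acidifies C4–H (also γ to the enone) and then accepts the methyl group. The precursor 26 has no carbinol and only three stereocentres on the bicyclic core. The forward steps need oxidation of the delocalised C4 anion on the face away from the C9 methyl, and equatorial methyl delivery to C5.

**Ring A at C2=C3.** Ketal 25 protects 26. Cutting C2=C3 of 25 by a retro-aldol condensation gives keto aldehyde 23, and both carbonyls of 23 are traced to the two olefins of diene 22 (ozonolysis). This cut is preferred to C1–C2 or C1–C10 because the C3 and C1 carbons can then travel through the organometallic steps as a vinyl group and a 1,1-disubstituted olefin. Only the C2 enolate of 23 can reach the aldehyde in a six-membered ring, so the closure has one productive mode.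

**C8–Br.** Bromide 22 comes from axial alcohol 21 by substitution with inversion, and 21 from ketone 20. The C8 carbonyl is kept until here because it is what makes C9 nucleophilic in the key step. The exchange is placed before ring A is closed, while C8 is the only carbonyl present, so the hydride step needs no chemoselectivity.

**C3–C4 and C9–C10 (key step).** Ketone 20 is cut at both bonds to give enone ketal 4, vinylmagnesium bromide 18 and allylic bromide 17. No other pair of cuts removes the quaternary C9, joins ring C to the core and sets the trans relation of the ring-A arms in one operation. The three precursors are a seven-carbon achiral enone, a two-carbon reagent and a chiral-pool fragment. The forward reaction must give face-selective 1,4-addition at a β-carbon flanked by the ketal, then C-alkylation of the regiodefined enolate anti to the new vinyl group.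

**Allylic bromide 17.** The allyl bromide is traced to allylsilane 16 (bromodesilylation), and 16 to acetic ester 14 by double (trimethylsilyl)methyl addition and Peterson elimination. The C13 bromide of 14 comes from alcohol 13 with inversion, and 13 from ketone 12 by catalyst-controlled reduction. A ketone at C13 is chosen because any oxygen delivered from the camphor skeleton is necessarily cis to the C11 arm, whereas the bromide must be cis and so needs the trans alcohol.

**Keto ester 12.** One-carbon homologation (Arndt–Eistert) links 12 through diazoketone 10 to keto acid 8. Acid 8 is the Curtius degradation product of (1R)-(+)-camphanic acid 5, in which C13 already carries oxygen and the C11 stereocentre is fixed.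

**Enone ketal 4.** Selective hydrogenation links 4 to quinone monoketal 3, which comes from 4-methoxy-2-methylphenol 1 and ethylene glycol 2 by oxidative dearomatisation.

## Roads not taken

**Alternative 1:** Ring C would be cut at C11–C15. Cu(OTf)2 with a chiral bis(oxazoline) would promote conrotatory 4π-closure of the 2-methoxycarbonyl divinyl ketone A1 to the cyclopentenone ester A2, creating the quaternary C11 catalytically.
- Merit: no dependence on the less common camphor antipode, and either enantiomer is accessible.
- Weak points: the step builds only ring C. A2 still needs the second C12 methyl, removal of the ester and the C14=C15 unsaturation, conversion of the C13 carbonyl into the bromide and of the benzyloxymethyl arm into the C2 linker. The whole core and the fragment union remain unsolved. Closure at a fully substituted terminus is slow, and the sense at C11 depends on the isomeric purity of the tetrasubstituted olefin of A1.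
- Comparison: for ring C alone the length is probably similar to the seven steps spent here on 17, and the catalytic origin of C11 is a real advantage. The chosen plan sets against it a C11 configuration that is bought rather than induced, and a key step that addresses the harder half of the molecule.

**Alternative 2:** Ring A would be closed last at C1–C2. CrCl2 with catalytic NiCl2 would convert dienyl triflate A3 into an alkenylchromium species that adds to the tethered C1 aldehyde, giving dienol A4.
- Merits: the closure is mild and tolerates both bromides, either C1 epimer serves, and A4 already holds the C4=C5 olefin with its methyl group. The diol could then come from epoxidation and trans-diaxial opening, arguably more reliable than enolate hydroxylation plus Grignard addition.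
- Weak points: the hard problems are moved upstream. A3 must already contain the C9 quaternary centre, the C8 bromide and ring C, and it needs a geometrically defined triflate at C2 beside the quaternary C11. The step also uses stoichiometric chromium.
- Comparison: Alternative 2 is better in the mildness of its end game. The chosen plan sets against it a single operation that creates C9 and joins the fragments.

**Alternative 3:** C4–C9 and C8–Br would be cut together. An electrophilic bromine source would add to the C8=C9 olefin of the ten-membered dienone A5, C4 of the facing olefin would close across the ring, and proton loss would give bicyclic bromo ketone A6.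
- Merits: the C8 bromide is installed during C–C bond formation by anti addition, which avoids the most doubtful substitution of the chosen plan. Rings A and B form at once, and few steps would remain.
- Weak points: A5 is a conformationally mobile macrocycle with an epimerisable C2. The bromonium ion must choose between two trisubstituted olefins. The configurations at C8 and C9 would rest on which ring conformer reacts, guided only by remote stereocentres.
- Comparison: if it worked it would be shorter and would solve C8 better. The chosen plan sets against it modular fragments, catalyst and substrate control with close precedent, and step-by-step checkpoints, and it accepts two SN2 brominations as the price.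

Key step: step 10

Assumptions: (1R)-(+)-camphanic acid 5 is treated as a purchasable chiral-pool acid of the (1S)-camphor series. The ligand in step 10 is whichever antipode is found to give the (6S) adduct; this is to be checked on 4 alone before 17 is committed, and both antipodes are commercial.

## Route

Step 1
Reactants: 1 4-methoxy-2-methylphenol; 2 ethylene glycol
Product: 3 7-methyl-1,4-dioxaspiro[4.5]deca-6,9-dien-8-one
Conditions: PhI(OAc)2, ethylene glycol (excess), CH2Cl2, 0 → 23 °C
Reagents that add atoms: none
Why: Oxidative dearomatisation of a p-alkoxyphenol by a trivalent iodine reagent; the glycol is captured at the para carbon and the dioxolane closes with loss of methanol, giving the quinone monoketal.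

Step 2
Reactants: 3 7-methyl-1,4-dioxaspiro[4.5]deca-6,9-dien-8-one
Product: 4 7-methyl-1,4-dioxaspiro[4.5]dec-6-en-8-one
Conditions: H2 (1 atm), RhCl(PPh3)3 (5 mol%), benzene, 23 °C
Reagents that add atoms: none
Why: Homogeneous hydrogenation with the monovalent rhodium complex reduces the disubstituted olefin of a cross-conjugated dienone and leaves the methyl-bearing trisubstituted one, as in the reduction of steroidal 1,4-dien-3-ones to 4-en-3-ones.

Step 3
Reactants: 5 (1R,4S)-4,7,7-trimethyl-3-oxo-2-oxabicyclo[2.2.1]heptane-1-carboxylic acid [(1R)-(+)-camphanic acid]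
Product: 8 (1S)-1,2,2-trimethyl-3-oxocyclopentane-1-carboxylic acid, via acyl azide 6 (not isolated), via bridgehead isocyanate 7 (not isolated)
Conditions: (PhO)2P(O)N3, Et3N, PhMe, 23 → 100 °C; then 2 M NaOH (aq), THF, 60 °C; then HCl (aq) to pH 2
Reagents that add atoms: sodium hydroxide (aqueous), [Na+].[OH-]
Why: Curtius rearrangement of an α-acyloxy acid proceeds with retention at the bridgehead; hydrolysis of the isocyanate and the lactone leaves a carbinolamine at C13 that collapses to the ketone (the classical Curtius degradation of α-oxygenated acids to carbonyl compounds). The C11 stereocentre is untouched.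

Step 4
Reactants: 8 (1S)-1,2,2-trimethyl-3-oxocyclopentane-1-carboxylic acid
Product: 10 2-diazo-1-[(1S)-1,2,2-trimethyl-3-oxocyclopentyl]ethan-1-one, via acid chloride 9 (not isolated)
Conditions: (COCl)2, DMF (cat.), CH2Cl2, 0 → 23 °C; concentrate; CH2N2 (3 equiv), Et2O, 0 °C
Reagents that add atoms: diazomethane, C=[N+]=[N-]
Why: First stage of the Arndt–Eistert homologation: the tertiary acid chloride acylates diazomethane, and the hindered ring ketone does not react with diazomethane in the absence of a Lewis acid.

Step 5
Reactants: 10 2-diazo-1-[(1S)-1,2,2-trimethyl-3-oxocyclopentyl]ethan-1-one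
Product: 12 methyl 2-[(1R)-1,2,2-trimethyl-3-oxocyclopentyl]acetate, via ketene 11 (not isolated)
Conditions: PhCO2Ag (10 mol%), Et3N, MeOH, 23 °C, dark
Reagents that add atoms: methanol, CO
Why: Silver-promoted Wolff rearrangement: the quaternary C11 migrates with retention and the ketene is trapped by methanol, giving the ring-C acetic ester.

Step 6
Reactants: 12 methyl 2-[(1R)-1,2,2-trimethyl-3-oxocyclopentyl]acetate
Product: 13 methyl 2-[(1R,3S)-3-hydroxy-1,2,2-trimethylcyclopentyl]acetate
Conditions: (R)-2-methyl-CBS-oxazaborolidine (15 mol%), BH3·SMe2, THF, −20 °C; MeOH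
Reagents that add atoms: none
Why: Corey–Bakshi–Shibata reduction: the catalyst distinguishes the quaternary C12 flank from the C14 methylene and should override the weak opposite bias of the remote C11 arm, setting 13S with the hydroxyl trans to the acetate arm. The minor cis epimer would lactonise and be separable.

Step 7
Reactants: 13 methyl 2-[(1R,3S)-3-hydroxy-1,2,2-trimethylcyclopentyl]acetate
Product: 14 methyl 2-[(1R,3R)-3-bromo-1,2,2-trimethylcyclopentyl]acetate
Conditions: CBr4, PPh3, 2,6-lutidine, PhMe, 0 → 60 °C
Reagents that add atoms: carbon tetrabromide, BrC(Br)(Br)Br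
Why: Appel reaction: bromide displaces the alkoxyphosphonium group with inversion, setting 13R with bromine cis to the arm. Substitution at a cyclopentyl carbon beside a quaternary centre has precedent in C17 inversions of ring-D steroids.

Step 8
Reactants: 14 methyl 2-[(1R,3R)-3-bromo-1,2,2-trimethylcyclopentyl]acetate
Product: 16 (2-{[(1R,3R)-3-bromo-1,2,2-trimethylcyclopentyl]methyl}prop-2-en-1-yl)trimethylsilane, via bis(silylmethyl) carbinol 15 (not isolated)
Conditions: Me3SiCH2MgCl (4 equiv), CeCl3 (4 equiv), THF, −78 → 23 °C; then silica gel, CH2Cl2, 23 °C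
Reagents that add atoms: (trimethylsilyl)methylmagnesium chloride, C[Si](C)(C)C[Mg]Cl
Why: Bunnelle allylsilane synthesis: the organocerium reagent adds twice to the ester, and Peterson elimination of one β-silyl group from the tertiary carbinol gives the 2-substituted allylsilane. The weakly basic reagent leaves the neopentylic secondary bromide alone.

Step 9
Reactants: 16 (2-{[(1R,3R)-3-bromo-1,2,2-trimethylcyclopentyl]methyl}prop-2-en-1-yl)trimethylsilane
Product: 17 (1R,3R)-3-bromo-1-[2-(bromomethyl)prop-2-en-1-yl]-1,2,2-trimethylcyclopentane
Conditions: NBS, propylene oxide, CH2Cl2, −78 °C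
Reagents that add atoms: N-bromosuccinimide, O=C1CCC(=O)N1Br
Why: Electrophilic bromodesilylation (SE2′) of an allylsilane: the β-silyl cation loses silicon, and because the allyl unit is 2-substituted the transposition is degenerate and one allylic bromide results.

Step 10
Reactants: 4 7-methyl-1,4-dioxaspiro[4.5]dec-6-en-8-one; 18 vinylmagnesium bromide; 17 (1R,3R)-3-bromo-1-[2-(bromomethyl)prop-2-en-1-yl]-1,2,2-trimethylcyclopentane
Product: 20 (6S,7S)-7-{2-[((1R,3R)-3-bromo-1,2,2-trimethylcyclopentyl)methyl]prop-2-en-1-yl}-6-ethenyl-7-methyl-1,4-dioxaspiro[4.5]decan-8-one, via bromomagnesium enolate 19 (not isolated)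
Conditions: CuBr·SMe2 (5 mol%), 1-[2-(diphenylphosphino)ferrocenyl]ethyldicyclohexylphosphine (Josiphos, 6 mol%, enantiomer matched to the required C4 configuration), t-BuOMe, −75 °C, 18 (1.25 equiv) added over 2 h to 4 (1.3 equiv); then 17 (1.0 equiv), DMPU, −75 → 0 °C
Reagents that add atoms: none
Why: The monovalent copper–diphosphine complex is transmetallated by 18, binds the enone as a π-complex and transfers vinyl to C4 through a trivalent copper σ-intermediate, releasing bromomagnesium enolate 19 with the enolate double bond fixed at C8=C9. The closest known reaction type is the copper-catalysed enantioselective conjugate addition of Grignard reagents to 2-methylcycloalkenones with alkylation of the magnesium enolate by allylic halides in the same flask, together with cuprate additions to quinone-monoketal enones. No ring is closed. C4 (S) is set by the catalyst, which selects the enone face. C9 (S) is set by the substrate: the bromide approaches 19 on the face opposite the C4 vinyl group, so the C3 and C10 arms end trans. The step needs 1,4- over 1,2-addition (slow addition of 18 to the ligated catalyst at low temperature, with 4 in slight excess so that little Grignard reagent remains when 17 is added). It also needs C-alkylation without enolate equilibration to C7 (reactive allylic bromide, DMPU, temperature held at or below 0 °C) and no reaction at the secondary bromide of 17, which is neopentylic and inert to the enolate. Because 17 is a single enantiomer, any minor enantiomer of 19 ends in a diastereomer of 20 that chromatography can remove.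

Step 11
Reactants: 20 (6S,7S)-7-{2-[((1R,3R)-3-bromo-1,2,2-trimethylcyclopentyl)methyl]prop-2-en-1-yl}-6-ethenyl-7-methyl-1,4-dioxaspiro[4.5]decan-8-one
Product: 21 (6S,7S,8R)-7-{2-[((1R,3R)-3-bromo-1,2,2-trimethylcyclopentyl)methyl]prop-2-en-1-yl}-6-ethenyl-7-methyl-1,4-dioxaspiro[4.5]decan-8-ol
Conditions: LiBH(s-Bu)3, THF, −78 °C; then NaOH (aq), H2O2, 0 °C
Reagents that add atoms: none
Why: The bulky trialkylborohydride attacks the C8 carbonyl along the equatorial path because the axial path is closed by the axial hydrogens at C4 and C6, as in selectride reductions of 4,4-dimethyl-3-keto triterpenoids. The axial 8R alcohol, cis to the C10 arm, should result.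

Step 12
Reactants: 21 (6S,7S,8R)-7-{2-[((1R,3R)-3-bromo-1,2,2-trimethylcyclopentyl)methyl]prop-2-en-1-yl}-6-ethenyl-7-methyl-1,4-dioxaspiro[4.5]decan-8-ol
Product: 22 (6S,7S,8S)-8-bromo-7-{2-[((1R,3R)-3-bromo-1,2,2-trimethylcyclopentyl)methyl]prop-2-en-1-yl}-6-ethenyl-7-methyl-1,4-dioxaspiro[4.5]decane
Conditions: CBr4, PPh3, 2,6-lutidine, PhMe, 23 → 70 °C
Reagents that add atoms: carbon tetrabromide, BrC(Br)(Br)Br
Why: Appel reaction with inversion: an axial alkoxyphosphonium group beside a quaternary carbon is the favourable case for SN2 on a chair (axial alcohols next to gem-dialkyl carbons are known to give equatorial bromides in bromoterpenoid work). The equatorial 8S bromide, cis to the C9 methyl, should result.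

Step 13
Reactants: 22 (6S,7S,8S)-8-bromo-7-{2-[((1R,3R)-3-bromo-1,2,2-trimethylcyclopentyl)methyl]prop-2-en-1-yl}-6-ethenyl-7-methyl-1,4-dioxaspiro[4.5]decane
Product: 23 (6R,7S,8S)-8-bromo-7-{3-[(1R,3R)-3-bromo-1,2,2-trimethylcyclopentyl]-2-oxopropyl}-7-methyl-1,4-dioxaspiro[4.5]decane-6-carbaldehyde
Conditions: O3, CH2Cl2/MeOH, −78 °C; then PPh3, −78 → 23 °C
Reagents that add atoms: ozone, [O-][O+]=O
Why: Ozonolysis with reductive work-up cleaves the vinyl group to the C3 aldehyde and the 1,1-disubstituted olefin to the C1 ketone; alkyl bromides and the ketal are inert to ozone at −78 °C.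

Step 14
Reactants: 23 (6R,7S,8S)-8-bromo-7-{3-[(1R,3R)-3-bromo-1,2,2-trimethylcyclopentyl]-2-oxopropyl}-7-methyl-1,4-dioxaspiro[4.5]decane-6-carbaldehyde
Product: 25 C5 ethylene ketal of (4aS,8S,8aS)-8-bromo-3-[(1R,3R)-3-bromo-1,2,2-trimethylcyclopentyl]-8a-methyl-4a,7,8,8a-tetrahydronaphthalene-2,5(1H,6H)-dione, via ring-A aldol 24 (not isolated)
Conditions: KOH (0.2 M), MeOH/THF, 0 → 23 °C
Reagents that add atoms: none
Why: Intramolecular aldol condensation of a 1,5-keto aldehyde: only the C2 enolate can reach the aldehyde through a six-membered transition state (the C10 enolate would close a four-membered ring), and E1cB dehydration gives the enone. C4 either keeps its configuration or epimerises without consequence, since it is made planar in step 16.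

Step 15
Reactants: 25 C5 ethylene ketal of (4aS,8S,8aS)-8-bromo-3-[(1R,3R)-3-bromo-1,2,2-trimethylcyclopentyl]-8a-methyl-4a,7,8,8a-tetrahydronaphthalene-2,5(1H,6H)-dione
Product: 26 (4aS,8S,8aS)-8-bromo-3-[(1R,3R)-3-bromo-1,2,2-trimethylcyclopentyl]-8a-methyl-4a,7,8,8a-tetrahydronaphthalene-2,5(1H,6H)-dione
Conditions: 2 M HCl (aq), THF, 23 °C
Reagents that add atoms: water, O
Why: Acid-catalysed ketal hydrolysis; the product is a vinylogous 1,3-diketone, and all its tautomers (and any C4 epimer) give the same anion in step 16.

Step 16
Reactants: 26 (4aS,8S,8aS)-8-bromo-3-[(1R,3R)-3-bromo-1,2,2-trimethylcyclopentyl]-8a-methyl-4a,7,8,8a-tetrahydronaphthalene-2,5(1H,6H)-dione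
Product: 28 (4aR,8S,8aS)-8-bromo-3-[(1R,3R)-3-bromo-1,2,2-trimethylcyclopentyl]-4a-hydroxy-8a-methyl-4a,7,8,8a-tetrahydronaphthalene-2,5(1H,6H)-dione, via potassium dienolate 27 (not isolated)
Conditions: KN(SiMe3)2 (1.05 equiv), THF, −78 → −40 °C; then 2-(benzenesulfonyl)-3-phenyloxaziridine, −78 °C; NH4Cl (aq)
Reagents that add atoms: 2-(benzenesulfonyl)-3-phenyloxaziridine, O=S(=O)(c1ccccc1)N1OC1c1ccccc1
Why: Davis enolate hydroxylation: C4–H, α to the C5 ketone and γ to the enone, is the most acidic proton, and the delocalised anion is oxidised at C4 because C2 is shielded by the quaternary C11. The bulky oxaziridine should approach anti to the angular C9 methyl, as electrophiles do at ring-fusion enolates beside an angular methyl in steroids, giving the trans-fused 4R carbinol.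

Step 17
Reactants: 28 (4aR,8S,8aS)-8-bromo-3-[(1R,3R)-3-bromo-1,2,2-trimethylcyclopentyl]-4a-hydroxy-8a-methyl-4a,7,8,8a-tetrahydronaphthalene-2,5(1H,6H)-dione
Product: 29 (4aR,5R,8S,8aS)-8-bromo-3-[(1R,3R)-3-bromo-1,2,2-trimethylcyclopentyl]-4a,5-dihydroxy-5,8a-dimethyl-4a,5,6,7,8,8a-hexahydronaphthalen-2(1H)-one
Conditions: MeMgBr (3 equiv), THF, −78 → −20 °C; NH4Cl (aq)
Reagents that add atoms: methylmagnesium bromide, C[Mg]Br
Why: Grignard addition to an α-hydroxy ketone: the C4 magnesium alkoxide activates and directs at the neighbouring C5 carbonyl, while the C1 enone, flanked by the C11-bearing C2 and the neopentylic C10, is slower. The axial C9 methyl blocks the 1,3-diaxial path, so methyl should enter equatorially, cis to the C4 oxygen, giving the axial 5R hydroxyl.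

## Compound list

1 | 4-methoxy-2-methylphenol | COc1ccc(O)c(C)c1 | starting material
2 | ethylene glycol | OCCO | starting material
3 | 7-methyl-1,4-dioxaspiro[4.5]deca-6,9-dien-8-one | CC1=CC2(C=CC1=O)OCCO2 | intermediate
4 | 7-methyl-1,4-dioxaspiro[4.5]dec-6-en-8-one | CC1=CC2(CCC1=O)OCCO2 | intermediate
5 | (1R,4S)-4,7,7-trimethyl-3-oxo-2-oxabicyclo[2.2.1]heptane-1-carboxylic acid, (1R)-(+)-camphanic acid | CC1(C)[C@@]2(C(=O)O)CC[C@]1(C)C(=O)O2 | starting material
6 | (1R,4S)-4,7,7-trimethyl-3-oxo-2-oxabicyclo[2.2.1]heptane-1-carbonyl azide | CC1(C)[C@@]2(C(=O)N=[N+]=[N-])CC[C@]1(C)C(=O)O2 | intermediate (not isolated)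
7 | (1R,4S)-1-isocyanato-4,7,7-trimethyl-2-oxabicyclo[2.2.1]heptan-3-one | CC1(C)[C@@]2(N=C=O)CC[C@]1(C)C(=O)O2 | intermediate (not isolated)
8 | (1S)-1,2,2-trimethyl-3-oxocyclopentane-1-carboxylic acid | CC1(C)C(=O)CC[C@]1(C)C(=O)O | intermediate
9 | (1S)-1,2,2-trimethyl-3-oxocyclopentane-1-carbonyl chloride | CC1(C)C(=O)CC[C@]1(C)C(=O)Cl | intermediate (not isolated)
10 | 2-diazo-1-[(1S)-1,2,2-trimethyl-3-oxocyclopentyl]ethan-1-one | CC1(C)C(=O)CC[C@]1(C)C(=O)C=[N+]=[N-] | intermediate
11 | 2-[(1R)-1,2,2-trimethyl-3-oxocyclopentyl]ethen-1-one (ketene) | CC1(C)C(=O)CC[C@]1(C)C=C=O | intermediate (not isolated)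
12 | methyl 2-[(1R)-1,2,2-trimethyl-3-oxocyclopentyl]acetate | CC1(C)C(=O)CC[C@]1(C)CC(=O)OC | intermediate
13 | methyl 2-[(1R,3S)-3-hydroxy-1,2,2-trimethylcyclopentyl]acetate (hydroxyl trans to the acetate arm) | CC1(C)[C@@H](O)CC[C@]1(C)CC(=O)OC | intermediate
14 | methyl 2-[(1R,3R)-3-bromo-1,2,2-trimethylcyclopentyl]acetate (bromine cis to the acetate arm) | CC1(C)[C@H](Br)CC[C@]1(C)CC(=O)OC | intermediate
15 | 2-{[(1R,3R)-3-bromo-1,2,2-trimethylcyclopentyl]methyl}-1,3-bis(trimethylsilyl)propan-2-ol | CC1(C)[C@H](Br)CC[C@]1(C)CC(O)(C[Si](C)(C)C)C[Si](C)(C)C | intermediate (not isolated)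
16 | (2-{[(1R,3R)-3-bromo-1,2,2-trimethylcyclopentyl]methyl}prop-2-en-1-yl)trimethylsilane | CC1(C)[C@H](Br)CC[C@]1(C)CC(=C)C[Si](C)(C)C | intermediate
17 | (1R,3R)-3-bromo-1-[2-(bromomethyl)prop-2-en-1-yl]-1,2,2-trimethylcyclopentane | CC1(C)[C@H](Br)CC[C@]1(C)CC(=C)CBr | intermediate
18 | vinylmagnesium bromide | C=C[Mg]Br | starting material
19 | bromomagnesium (6S)-6-ethenyl-7-methyl-1,4-dioxaspiro[4.5]dec-7-en-8-olate | C=C[C@H]1C(C)=C(O[Mg]Br)CCC12OCCO2 | intermediate (not isolated)
20 | (6S,7S)-7-{2-[((1R,3R)-3-bromo-1,2,2-trimethylcyclopentyl)methyl]prop-2-en-1-yl}-6-ethenyl-7-methyl-1,4-dioxaspiro[4.5]decan-8-one (vinyl and allyl arms trans) | C=C[C@H]1[C@](C)(CC(=C)C[C@@]2(C)CC[C@@H](Br)C2(C)C)C(=O)CCC13OCCO3 | intermediate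
21 | (6S,7S,8R)-7-{2-[((1R,3R)-3-bromo-1,2,2-trimethylcyclopentyl)methyl]prop-2-en-1-yl}-6-ethenyl-7-methyl-1,4-dioxaspiro[4.5]decan-8-ol (hydroxyl cis to the allyl arm) | C=C[C@H]1[C@](C)(CC(=C)C[C@@]2(C)CC[C@@H](Br)C2(C)C)[C@H](O)CCC13OCCO3 | intermediate
22 | (6S,7S,8S)-8-bromo-7-{2-[((1R,3R)-3-bromo-1,2,2-trimethylcyclopentyl)methyl]prop-2-en-1-yl}-6-ethenyl-7-methyl-1,4-dioxaspiro[4.5]decane (bromine cis to the C7 methyl) | C=C[C@H]1[C@](C)(CC(=C)C[C@@]2(C)CC[C@@H](Br)C2(C)C)[C@@H](Br)CCC13OCCO3 | intermediate
23 | (6R,7S,8S)-8-bromo-7-{3-[(1R,3R)-3-bromo-1,2,2-trimethylcyclopentyl]-2-oxopropyl}-7-methyl-1,4-dioxaspiro[4.5]decane-6-carbaldehyde | O=C[C@H]1[C@](C)(CC(=O)C[C@@]2(C)CC[C@@H](Br)C2(C)C)[C@@H](Br)CCC13OCCO3 | intermediate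
24 | ring-A aldol: C3-hydroxy C1-ketone with C2–C3 bond formed, C5 ethylene ketal, trans ring fusion, C2 and C3 as a mixture | CC1(C)[C@H](Br)CC[C@]1(C)C1C(O)[C@@H]2C3(OCCO3)CC[C@H](Br)[C@@]2(C)CC1=O | intermediate (not isolated)
25 | C5 ethylene ketal of (4aS,8S,8aS)-8-bromo-3-[(1R,3R)-3-bromo-1,2,2-trimethylcyclopentyl]-8a-methyl-4a,7,8,8a-tetrahydronaphthalene-2,5(1H,6H)-dione | CC1(C)[C@H](Br)CC[C@]1(C)C1=C[C@@H]2C3(OCCO3)CC[C@H](Br)[C@@]2(C)CC1=O | intermediate
26 | (4aS,8S,8aS)-8-bromo-3-[(1R,3R)-3-bromo-1,2,2-trimethylcyclopentyl]-8a-methyl-4a,7,8,8a-tetrahydronaphthalene-2,5(1H,6H)-dione | CC1(C)[C@H](Br)CC[C@]1(C)C1=C[C@@H]2C(=O)CC[C@H](Br)[C@@]2(C)CC1=O | intermediate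
27 | potassium dienolate of 26 (C4=C5 enolate conjugated with the C2=C3–C1=O enone) | CC1(C)[C@H](Br)CC[C@]1(C)C1=CC2=C([O-])CC[C@H](Br)[C@@]2(C)CC1=O.[K+] | intermediate (not isolated)
28 | (4aR,8S,8aS)-8-bromo-3-[(1R,3R)-3-bromo-1,2,2-trimethylcyclopentyl]-4a-hydroxy-8a-methyl-4a,7,8,8a-tetrahydronaphthalene-2,5(1H,6H)-dione | CC1(C)[C@H](Br)CC[C@]1(C)C1=C[C@]2(O)C(=O)CC[C@H](Br)[C@@]2(C)CC1=O | intermediate
29 | (4aR,5R,8S,8aS)-8-bromo-3-[(1R,3R)-3-bromo-1,2,2-trimethylcyclopentyl]-4a,5-dihydroxy-5,8a-dimethyl-4a,5,6,7,8,8a-hexahydronaphthalen-2(1H)-one | CC1(C)[C@H](Br)CC[C@]1(C)C1=C[C@]2(O)[C@](C)(O)CC[C@H](Br)[C@@]2(C)CC1=O | target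

## Step count and risk

Total steps: 17. Longest linear sequence: 15 (steps 3–17, from 5). The ring-B enone 4 is a two-step branch.

Least certain steps:

**Step 10 (key step).** What may go wrong:
- incomplete facial discrimination in the vinyl transfer, since vinyl Grignard reagents come in THF, which erodes selectivity with ferrocenyl diphosphines, and the β-carbon is flanked by the ketal;
- competing 1,2-addition;
- sluggish alkylation of the magnesium enolate at the congested C9, allowing proton transfer to the C7 enolate and over-alkylation.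

Fallback, from 4: a stoichiometric vinyl cuprate (18, CuI, Me3SiCl, THF, −78 °C) gives the racemic trimethylsilyl enol ether F1. MeLi releases the regiodefined racemic lithium enolate F2, which is alkylated by 17 in THF/DMPU. Because 17 is enantiopure, the two trans products are diastereomers, 20 and its (6R,7R) isomer F3, and chromatography returns the route to 20 at the cost of half the ring-B material.

**Step 7.** What may go wrong: the ester carbonyl lies on the face from which bromide must enter and could displace the activated C13 oxygen itself (lactone formation or net retention). Ionisation with methyl shift from C12 is also possible. Fallback, from 13: remove the participating ester first. The Bunnelle sequence of step 8 (one extra equivalent of reagent for the free hydroxyl) gives (1S,3R)-2,2,3-trimethyl-3-{2-[(trimethylsilyl)methyl]prop-2-en-1-yl}cyclopentan-1-ol F4. NBS as in step 9 gives (1S,3R)-3-[2-(bromomethyl)prop-2-en-1-yl]-2,2,3-trimethylcyclopentan-1-ol F5, and the Appel bromination is run last on F5, returning at 17.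

**Step 12.** What may go wrong: ionisation of the activated neopentylic alcohol with 1,2-shift of the C9 methyl, anti elimination toward C7, or participation by the arm olefin or a ketal oxygen instead of direct displacement. Fallback, from 21: separate activation from substitution. Chloromethanesulfonyl chloride and pyridine give the chloromethanesulfonate of 21 F6, which is isolated and displaced by excess LiBr in DMF with inversion, returning at 22.

**Step 14.** What may go wrong: β-elimination of a ketal oxygen from the aldehyde enolate before ring closure, arrest at the β-hydroxy ketone, or base-induced loss of HBr. Fallback, from 23: kinetic closure with LiN(SiMe3)2 in THF at −78 °C gives aldol 24, which is isolated. MsCl/Et3N converts it into the mesylate of 24 F7, and DBU eliminates it, returning at 25.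

**Step 16.** What may go wrong: deprotonation at C6 or C10 in place of C4, oxidant approach on the face of the C9 methyl (poor facial selectivity), or α-ketol rearrangement of the product alkoxide. Fallback, from 26: soft enolisation (Me3SiOTf, Et3N, CH2Cl2) gives the trimethylsilyl dienol ether of 26 F8. Dimethyldioxirane epoxidises its enol ether double bond at −78 °C (Rubottom oxidation), and mild acid work-up returns the route at 28.

**Step 17.** What may go wrong: addition to the C1 enone carbonyl, enolisation toward C6, or methyl delivery to the wrong face of C5. Fallback, from 26 (bypassing 28): KN(SiMe3)2 and PhNTf2 give the C5 dienyl triflate F9. Stille coupling with Me4Sn (Pd(PPh3)4, a zerovalent palladium catalyst, LiCl, DMF) gives the 5-methyl dienone F10. m-CPBA epoxidises the electron-rich C4=C5 bond anti to the angular methyl to give the 4,5-epoxide F11. Acid-catalysed hydration (HClO4, aqueous THF) opens F11 at C5 in the trans-diaxial sense and returns the route at 29.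

## Further compounds

F1 | step 10 | racemic trimethyl[(6-ethenyl-7-methyl-1,4-dioxaspiro[4.5]dec-7-en-8-yl)oxy]silane | C=CC1C(C)=C(O[Si](C)(C)C)CCC12OCCO2
F2 | step 10 | racemic lithium 6-ethenyl-7-methyl-1,4-dioxaspiro[4.5]dec-7-en-8-olate | C=CC1C(C)=C([O-])CCC12OCCO2.[Li+]
F3 | step 10 | (6R,7R) diastereomer of 20 | C=C[C@@H]1[C@@](C)(CC(=C)C[C@@]2(C)CC[C@@H](Br)C2(C)C)C(=O)CCC13OCCO3
F4 | step 7 | (1S,3R)-2,2,3-trimethyl-3-{2-[(trimethylsilyl)methyl]prop-2-en-1-yl}cyclopentan-1-ol | CC1(C)[C@@H](O)CC[C@]1(C)CC(=C)C[Si](C)(C)C
F5 | step 7 | (1S,3R)-3-[2-(bromomethyl)prop-2-en-1-yl]-2,2,3-trimethylcyclopentan-1-ol | CC1(C)[C@@H](O)CC[C@]1(C)CC(=C)CBr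
F6 | step 12 | chloromethanesulfonate of 21 | C=C[C@H]1[C@](C)(CC(=C)C[C@@]2(C)CC[C@@H](Br)C2(C)C)[C@H](OS(=O)(=O)CCl)CCC13OCCO3
F7 | step 14 | mesylate of aldol 24 | CC1(C)[C@H](Br)CC[C@]1(C)C1C(OS(C)(=O)=O)[C@@H]2C3(OCCO3)CC[C@H](Br)[C@@]2(C)CC1=O
F8 | step 16 | trimethylsilyl dienol ether of 26 | CC1(C)[C@H](Br)CC[C@]1(C)C1=CC2=C(O[Si](C)(C)C)CC[C@H](Br)[C@@]2(C)CC1=O
F9 | step 17 | C5 dienyl triflate of 26 | CC1(C)[C@H](Br)CC[C@]1(C)C1=CC2=C(OS(=O)(=O)C(F)(F)F)CC[C@H](Br)[C@@]2(C)CC1=O
F10 | step 17 | (8S,8aS)-8-bromo-3-[(1R,3R)-3-bromo-1,2,2-trimethylcyclopentyl]-5,8a-dimethyl-6,7,8,8a-tetrahydronaphthalen-2(1H)-one | CC1(C)[C@H](Br)CC[C@]1(C)C1=CC2=C(C)CC[C@H](Br)[C@@]2(C)CC1=O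
F11 | step 17 | 4,5-epoxide of F10 with oxygen anti to the C9 methyl | CC1(C)[C@H](Br)CC[C@]1(C)C1=C[C@@]23O[C@@]3(C)CC[C@H](Br)[C@@]2(C)CC1=O
A1 | alternative 1 | methyl 6-(benzyloxy)-4,5-dimethyl-2-methylidene-3-oxohex-4-enoate (single olefin isomer) | COC(=O)C(=C)C(=O)C(C)=C(C)COCc1ccccc1
A2 | alternative 1 | ring-C cyclopentenone ester | COC(=O)C1=C[C@](C)(COCc2ccccc2)[C@H](C)C1=O
A3 | alternative 2 | C2 dienyl triflate with C1 aldehyde tethered through C10 | CC1(C)[C@H](Br)CC[C@]1(C)/C(OS(=O)(=O)C(F)(F)F)=C/C1=C(C)CC[C@H](Br)[C@@]1(C)CC=O
A4 | alternative 2 | ring-A dienol | CC1(C)[C@H](Br)CC[C@]1(C)C1=CC2=C(C)CC[C@H](Br)[C@@]2(C)C[C@@H]1O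
A5 | alternative 3 | ten-membered (E,E)-dienone bearing ring C at C2 | CC1(C)[C@H](Br)CC[C@]1(C)[C@H]1C/C=C(C)/CC/C=C(C)/CC1=O
A6 | alternative 3 | bicyclic bromo ketone with C4=C5 olefin | CC1(C)[C@H](Br)CC[C@]1(C)[C@H]1CC2=C(C)CC[C@H](Br)[C@@]2(C)CC1=O
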